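| flask | starting material | coupling partner | temperature | remark | time |
|---|---|---|---|---|---|
| dawn | 0.15 M | 0.375 M | 25 °C | run made earlier |  |
| summer | 0.075 M | 0.375 M | 25 °C | run made earlier |  |
| north | 0.15 M | 0.375 M | 25 °C | everything together at the start | 2.5 d |
| west | 0.15 M | 0.375 M (fed, over 40 h) |  | the addition at 5 °C, then warmed to 25 °C; the feed brings no volume worth counting | 2.5 d |
| south-west | 0.15 M (fed, over 40 h) | 0.375 M | 25 °C | all else is in the flask from the start; the feed brings no volume worth counting | 2.5 d |
| north-east | 0.15 M | 0.375 M (fed, over 40 h) | 25 °C | all else is in the flask from the start; the feed brings no volume worth counting | 2.5 d |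

- dawn (time / h: over-reaction product / %, mono adduct / %): 8.00: 6.8, 8.5; 15.0: 12.5, 6.9; 20.0: 16.3, 6.2; 30.0: 21.9, 5.8; 40.0: 26.0, 4.2
- summer (time / h: over-reaction product / %, mono adduct / %): 1.50: 1.0, 3.8; 5.00: 3.7, 7.7; 8.00: 6.9, 8.6; 12.0: 11.5, 7.3; 20.0: 19.4, 6.3

(readings scatter by 0.5 percentage points)

- reactions considered so far: starting material + coupling partner -> mono adduct; coupling partner + mono adduct -> over-reaction product; starting material + coupling partner -> other mono adduct; coupling partner + other mono adduct -> double product; coupling partner + mono adduct -> double product
- the earlier runs do not show what temperature does; that part of a forecast is a guess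

- the flask that comes out highest in amount of over-reaction product, in percent of the starting material charged, or "all alike" when all lie within 1.5 percentage points (north / west / south-west / north-east / all alike)
- over-reaction product at the end, in percent of the starting material charged, north
- over-reaction product at the end, in percent of the starting material charged, west
- over-reaction product at the end, in percent of the starting material charged, south-west
- over-reaction product at the end, in percent of the starting material charged, north-east

- At 0.15 M, starting material stood lower than coupling partner at 0.375 M, so it was the limiting reagent, and I wrote its balance: c(starting material) falls in proportion to itself and to c(coupling partner).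
- The dawn run held twice the starting material of the summer run; at 8.00 h they read 6.8 % and 6.9 % of over-reaction product, but at 20.0 h they read 16.3 % and 19.4 %, so I carried percent curves between flasks as a rough guide.
- In dawn, over-reaction product gained 5.6 percentage points, then 4.1 points, over equal stretches of 10.0 h. That shrinking read as a plateau near 37.2 % and a decay rate of 0.0312 h⁻¹.
- I folded this into one number: N, the decay rate read in dawn times the hours in the flask, which is 1.87 for north. The product is then the plateau times one minus exp(−N).
- That gave 31.5 % for north. North-east, counting each feed hour as 0.5 of an hour in north, gave 26.5 %. South-west, averaged over arrival times, gave 25.8 %. West, with its cold hours counted as nothing, which is a guess, gave 17.3 %. North came out higher than the others.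
- One number was not quite enough: it gave 17.3 % for summer at 20.0 h, lower than the 19.4 % read, a gap of 2.1 points.
- The forecast said 32 %, 20 %, 25 % and 26 % for north, west, south-west and north-east, with north highest, on the ground that “every step looks first order in partner”.

The flasks gave 30.5 %, 18.5 %, 25.0 % and 25.5 %, in that order, with north highest.

    starting material + coupling partner → mono adduct (k = 0.0860 L mol⁻¹ h⁻¹, Ea = 76.0 kJ mol⁻¹)
    coupling partner + mono adduct → over-reaction product (k = 0.410 L mol⁻¹ h⁻¹, Ea = 62.0 kJ mol⁻¹)
    starting material + coupling partner → other mono adduct (k = 0.0370 L mol⁻¹ h⁻¹, Ea = 74.0 kJ mol⁻¹)
    coupling partner + other mono adduct → double product (k = 0.00120 L mol⁻¹ h⁻¹, Ea = 96.0 kJ mol⁻¹)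
    coupling partner + mono adduct → double product (k = 0.330 L mol⁻¹ h⁻¹, Ea = 85.0 kJ mol⁻¹)
    (constants at 25 °C)

- North kept 17.6 % of its starting material at 2.50 d, and exp(−N) for north gives 15.4 %; N was read off gains of over-reaction product, not off this balance.
- For a neighbour of north with 1.5 M of coupling partner, N scaled to 7.48, which gives 0.0564 % of starting material left and 37.2 % of over-reaction product; the computed flask held 0.00848 % and 38.7 %.

All runs stem from a simulated flask on assumed constants, and the scatter is random.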